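The route rests on cutting the dihydrofuran ring of the styryl-bearing benzofuran at C2: the C2–C3 and C2–O1 bonds are both made in one [4+1] annulation. The step exploits the resorcinol ring of the terminal stilbene unit, whose carbon between the two oxygens (C3a) and one of those oxygens (O1) frame a latent o-quinone methide with C3 as its methide carbon. The precursor is an o-hydroxybenzhydryl sulfone that already carries the first dihydrobenzofuran and the stilbene; a 4-oxybenzyl ylide of an enantiopure sulfide brings in C2 with its aryl group, closes the ring trans and sets both stereocentres under reagent control. The same annulation with the enantiomeric sulfide builds the first dihydrobenzofuran earlier.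

Key step: step 14

Assumption: the sense of induction of the isothiocineole benzylides is taken from their aldehyde epoxidation (the (1R,4R,5R)-sulfide is taken as the one that gives (R,R)-stilbene oxide, which corresponds spatially to 2S in the dihydrobenzofuran); if it is the reverse, sulfides 11 and 22 simply change places between steps 6 and 12. Both enantiomers of the sulfide are treated as purchasable, each being otherwise one step from the corresponding limonene and sulfur.

MOM = methoxymethyl throughout.

**Step 1**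
Reactants: 1 4-bromo-2,6-dimethoxybenzaldehyde
Product: 2 4-bromo-2,6-dihydroxybenzaldehyde
Conditions: BBr3 (2.5 equiv), CH2Cl2, −78 °C → 0 °C; H2O
Reagents that add atoms: none
Why: Lewis-acid cleavage of both aryl methyl ethers, assisted by chelation to the ortho formyl group, should leave the aryl bromide and the aldehyde untouched.

**Step 2**
Reactants: 2 4-bromo-2,6-dihydroxybenzaldehyde
Product: 3 4-bromo-2-hydroxy-6-(methoxymethoxy)benzaldehyde
Conditions: MOMCl (1.05 equiv), i-Pr2NEt (1.1 equiv), CH2Cl2, 0 °C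
Reagents that add atoms: chloromethyl methyl ether, COCCl
Why: Williamson-type O-alkylation should stop after one hydroxyl because the second is held in a hydrogen bond to the formyl oxygen, which desymmetrises the ring.

**Step 3**
Reactants: 4 5-bromobenzene-1,3-diol
Product: 5 1-bromo-3,5-bis(methoxymethoxy)benzene
Conditions: NaH (2.4 equiv), MOMCl (2.4 equiv), DMF, 0 °C → rt
Reagents that add atoms: chloromethyl methyl ether, COCCl
Why: Twofold Williamson etherification of the phenoxides gives the acetal-protected aryl bromide.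

**Step 4**
Reactants: 5 1-bromo-3,5-bis(methoxymethoxy)benzene; 3 4-bromo-2-hydroxy-6-(methoxymethoxy)benzaldehyde
Product: 8 racemic 5-bromo-2-{[3,5-bis(methoxymethoxy)phenyl](4-methylbenzenesulfonyl)methyl}-3-(methoxymethoxy)phenol, via Grignard reagent 6 (not isolated), via carbinol 7 (not isolated)
Conditions: 5 (2.3 equiv), Mg turnings, I2 (cat.), THF, 50 °C; then 3, THF, 0 °C → rt; then p-TolSO2H (6 equiv), CH2Cl2, 0 °C → rt
Reagents that add atoms: p-toluenesulfinic acid, Cc1ccc(cc1)S(=O)O
Why: Grignard 1,2-addition to the aldehyde (the first equivalent deprotonates the phenol) is followed by acid ionisation of the o-hydroxybenzhydrol and S-alkylation of the sulfinate, giving a bench-stable quinone methide precursor whose new stereocentre is formed racemic and is erased in step 7.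

**Step 5**
Reactants: 9 4-(hydroxymethyl)-2-methoxyphenol (vanillyl alcohol)
Product: 10 [3-methoxy-4-(methoxymethoxy)phenyl]methanol
Conditions: MOMCl (1.1 equiv), K2CO3, acetone, 0 °C → rt
Reagents that add atoms: chloromethyl methyl ether, COCCl
Why: Carbonate deprotonates only the phenol, so the Williamson etherification should be chemoselective over the benzylic alcohol.

**Step 6**
Reactants: 10 [3-methoxy-4-(methoxymethoxy)phenyl]methanol; 11 (1R,4R,5R)-isothiocineole
Product: 13 (1R,4R,5R)-6-[3-methoxy-4-(methoxymethoxy)benzyl]-4,7,7-trimethyl-6-thiabicyclo[3.2.1]octan-6-ium tetrafluoroborate, via benzylic bromide 12 (not isolated)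
Conditions: CBr4 (1.05 equiv), PPh3 (1.05 equiv), CH2Cl2, 0 °C; then 11, NaBF4, CH2Cl2/H2O, rt
Reagents that add atoms: sodium tetrafluoroborate, [Na+].F[B-](F)(F)F
Why: Appel bromination under neutral conditions is followed by SN2 S-alkylation of the sulfide on the less hindered face of sulfur (one sulfonium diastereomer expected) and anion metathesis.

**Step 7**
Reactants: 8 racemic o-hydroxybenzhydryl sulfone; 13 sulfonium tetrafluoroborate
Product: 16 (2S,3S)-6-bromo-3-[3,5-bis(methoxymethoxy)phenyl]-2-[3-methoxy-4-(methoxymethoxy)phenyl]-4-(methoxymethoxy)-2,3-dihydro-1-benzofuran, via sulfonium ylide 14 (not isolated), via o-quinone methide 15 (not isolated)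
Conditions: Cs2CO3 (3 equiv), MeCN/CH2Cl2, 4 Å MS, 0 °C → rt
Reagents that add atoms: none
Why: Proposed new method: carbonate releases o-quinone methide 15 from 8 by 1,4-elimination of sulfinate and forms ylide 14 from 13; conjugate addition of the ylide carbon to the methide carbon and 5-exo-tet displacement of the sulfide by the regenerated phenoxide (inversion at C2) should give the trans ring, with C2 set by the sulfide-controlled ylide face and C3 by the anti approach of the two aryl groups; the closest known reaction types are the [4+1] annulation of o-quinone methides from 2-(1-tosylalkyl)phenols with carbonyl-stabilised sulfur ylides and the isothiocineole benzylide epoxidation of aldehydes.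

**Step 8**
Reactants: 17 4-hydroxybenzaldehyde
Product: 18 4-(methoxymethoxy)benzaldehyde
Conditions: MOMCl (1.2 equiv), K2CO3, acetone, rt
Reagents that add atoms: chloromethyl methyl ether, COCCl
Why: Williamson etherification of the acidic phenol.

**Step 9**
Reactants: 18 4-(methoxymethoxy)benzaldehyde
Product: 19 1-ethenyl-4-(methoxymethoxy)benzene
Conditions: Ph3PCH3Br, KOt-Bu, THF, 0 °C → rt
Reagents that add atoms: methyltriphenylphosphonium bromide, C[P+](c1ccccc1)(c1ccccc1)c1ccccc1.[Br-]
Why: Wittig methylenation of a non-enolisable aromatic aldehyde.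

**Step 10**
Reactants: 3 4-bromo-2-hydroxy-6-(methoxymethoxy)benzaldehyde; 19 1-ethenyl-4-(methoxymethoxy)benzene
Product: 20 2-hydroxy-6-(methoxymethoxy)-4-{(E)-2-[4-(methoxymethoxy)phenyl]ethenyl}benzaldehyde
Conditions: Pd(OAc)2 (5 mol%), P(o-tol)3 (10 mol%), Et3N, DMF, 100 °C
Reagents that add atoms: none
Why: Mizoroki–Heck coupling of an aryl bromide activated by the para formyl group; syn insertion and syn β-hydride elimination should give the E-stilbene.

**Step 11**
Reactants: 18 4-(methoxymethoxy)benzaldehyde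
Product: 21 [4-(methoxymethoxy)phenyl]methanol
Conditions: NaBH4, MeOH, 0 °C
Reagents that add atoms: none
Why: Borohydride reduction of the aldehyde.

**Step 12**
Reactants: 21 [4-(methoxymethoxy)phenyl]methanol; 22 (1S,4S,5S)-isothiocineole
Product: 24 (1S,4S,5S)-6-[4-(methoxymethoxy)benzyl]-4,7,7-trimethyl-6-thiabicyclo[3.2.1]octan-6-ium tetrafluoroborate, via benzylic bromide 23 (not isolated)
Conditions: CBr4 (1.05 equiv), PPh3 (1.05 equiv), CH2Cl2, 0 °C; then 22, NaBF4, CH2Cl2/H2O, rt
Reagents that add atoms: sodium tetrafluoroborate, [Na+].F[B-](F)(F)F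
Why: Appel bromination and SN2 S-alkylation as in step 6, here with the enantiomeric sulfide.

**Step 13**
Reactants: 16 (2S,3S)-6-bromo-dihydrobenzofuran; 20 stilbene salicylaldehyde
Product: 28 o-hydroxybenzhydryl p-tolyl sulfone joining the 6-position of the dihydrobenzofuran to the stilbene ring (two epimers at the sulfonyl carbon), via aryllithium 25 (not isolated), via sodium phenoxide 26 (not isolated), via carbinol 27 (not isolated)
Conditions: 16 (1.2 equiv), n-BuLi (1.2 equiv), THF, −78 °C; 20 + NaH (1.0 equiv), THF, 0 °C, added at −78 °C, → −20 °C; then p-TolSO2H (6 equiv), CH2Cl2, 0 °C → rt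
Reagents that add atoms: p-toluenesulfinic acid, Cc1ccc(cc1)S(=O)O
Why: Bromine–lithium exchange and 1,2-addition of the aryllithium to the aldehyde (phenol masked as its sodium salt) are followed by sulfination of the labile carbinol as in step 4; the benzhydryl stereocentre forms without control and becomes planar in step 14.

**Step 14**
Reactants: 28 o-hydroxybenzhydryl sulfone; 24 sulfonium tetrafluoroborate
Product: 31 heptakis-O-MOM gnetin K, (2R,3R) in the new styryl-bearing dihydrobenzofuran and (2S,3S) in the first one, via sulfonium ylide 29 (not isolated), via o-quinone methide 30 (not isolated)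
Conditions: Cs2CO3 (3 equiv), MeCN/CH2Cl2, 4 Å MS, 0 °C → rt, dark
Reagents that add atoms: none
Why: Proposed new method: Cs2CO3 turns the phenol of 28 into its phenoxide, which expels p-toluenesulfinate to give o-quinone methide 30, and deprotonates 24 to ylide 29; the ylide carbon adds to the methide carbon (future C3) in a conjugate addition that re-aromatises the ring as its phenoxide, which then displaces the sulfide from the ylide-derived carbon (future C2) with inversion. The closest known reactions are the [4+1] annulation of o-quinone methides, released from 2-(1-tosylalkyl)phenols by carbonate, with carbonyl-stabilised sulfur ylides to trans-2,3-dihydrobenzofurans, and the epoxidation of aldehydes with isothiocineole benzylides; new is a non-racemic, semi-stabilised benzylic ylide on an o-quinone methide. The one ring that closes, the dihydrofuran ring, forms by 5-exo-tet SN2 attack of O1 on C2 after the intermolecular C2–C3 bond formation. C2 is controlled by the sulfide, which fixes the ylide conformation and shields one of its faces, and C3 is controlled relative to C2 by the anti arrangement of the two aryl groups in the addition and by the faster closure (with possible reversal of the addition) of the betaine that leads to the trans ring. The step needs diastereoselectivity with respect to the two existing stereocentres of 28, which lie too far from the reacting carbons to interfere, so the (1S,4S,5S)-sulfide alone should deliver 2R,3R. It also needs site selectivity, secured because only one ortho hydroxyl is free (one quinone methide only) and because only attack at the methide carbon, not at the styryl terminus, restores aromaticity.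

**Step 15**
Reactants: 31 heptakis-O-MOM gnetin K
Product: 32 gnetin K
Conditions: HCl (3 M aq.), MeOH/THF, 45 °C, argon, dark
Reagents that add atoms: none
Why: Acid-catalysed acetal exchange removes all seven MOM groups as dimethoxymethane; the aryl methyl ether is inert, and any reversible opening of the 2-(4-hydroxyaryl)dihydrofuran rings can only return to the trans isomers, which are the thermodynamic ones.

**Compound list**

1 | 4-bromo-2,6-dimethoxybenzaldehyde | COc1cc(Br)cc(OC)c1C=O | starting material
2 | 4-bromo-2,6-dihydroxybenzaldehyde | Oc1cc(Br)cc(O)c1C=O | intermediate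
3 | 4-bromo-2-hydroxy-6-(methoxymethoxy)benzaldehyde | COCOc1cc(Br)cc(O)c1C=O | intermediate
4 | 5-bromobenzene-1,3-diol | Oc1cc(O)cc(Br)c1 | starting material
5 | 1-bromo-3,5-bis(methoxymethoxy)benzene | COCOc1cc(OCOC)cc(Br)c1 | intermediate
6 | [3,5-bis(methoxymethoxy)phenyl]magnesium bromide | COCOc1cc(OCOC)cc([Mg]Br)c1 | intermediate
7 | racemic 5-bromo-2-{[3,5-bis(methoxymethoxy)phenyl](hydroxy)methyl}-3-(methoxymethoxy)phenol | OC(c1cc(OCOC)cc(OCOC)c1)c1c(O)cc(Br)cc1OCOC | intermediate
8 | racemic 5-bromo-2-{[3,5-bis(methoxymethoxy)phenyl](4-methylbenzenesulfonyl)methyl}-3-(methoxymethoxy)phenol | Cc1ccc(cc1)S(=O)(=O)C(c1cc(OCOC)cc(OCOC)c1)c1c(O)cc(Br)cc1OCOC | intermediate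
9 | 4-(hydroxymethyl)-2-methoxyphenol (vanillyl alcohol) | COc1cc(CO)ccc1O | starting material
10 | [3-methoxy-4-(methoxymethoxy)phenyl]methanol | COCOc1ccc(CO)cc1OC | intermediate
11 | (1R,4R,5R)-4,7,7-trimethyl-6-thiabicyclo[3.2.1]octane ((1R,4R,5R)-isothiocineole) | C[C@@H]1CC[C@@H]2C[C@H]1SC2(C)C | starting material
12 | 4-(bromomethyl)-2-methoxy-1-(methoxymethoxy)benzene | COCOc1ccc(CBr)cc1OC | intermediate
13 | (1R,4R,5R)-6-[3-methoxy-4-(methoxymethoxy)benzyl]-4,7,7-trimethyl-6-thiabicyclo[3.2.1]octan-6-ium tetrafluoroborate (one diastereomer at sulfur, benzyl on the less hindered face; sulfur configuration not written) | C[C@@H]1CC[C@@H]2C[C@H]1[S+](Cc1ccc(OCOC)c(OC)c1)C2(C)C.F[B-](F)(F)F | intermediate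
14 | sulfonium ylide of 13 (benzylic carbanion on sulfur) | C[C@@H]1CC[C@@H]2C[C@H]1[S+]([CH-]c1ccc(OCOC)c(OC)c1)C2(C)C | intermediate
15 | 6-{[3,5-bis(methoxymethoxy)phenyl]methylidene}-3-bromo-5-(methoxymethoxy)cyclohexa-2,4-dien-1-one | O=C1C=C(Br)C=C(OCOC)C1=Cc1cc(OCOC)cc(OCOC)c1 | intermediate
16 | (2S,3S)-6-bromo-3-[3,5-bis(methoxymethoxy)phenyl]-2-[3-methoxy-4-(methoxymethoxy)phenyl]-4-(methoxymethoxy)-2,3-dihydro-1-benzofuran (trans) | COc1cc([C@H]2Oc3cc(Br)cc(OCOC)c3[C@@H]2c2cc(OCOC)cc(OCOC)c2)ccc1OCOC | intermediate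
17 | 4-hydroxybenzaldehyde | O=Cc1ccc(O)cc1 | starting material
18 | 4-(methoxymethoxy)benzaldehyde | COCOc1ccc(C=O)cc1 | intermediate
19 | 1-ethenyl-4-(methoxymethoxy)benzene | COCOc1ccc(C=C)cc1 | intermediate
20 | 2-hydroxy-6-(methoxymethoxy)-4-{(E)-2-[4-(methoxymethoxy)phenyl]ethenyl}benzaldehyde | O=Cc1c(O)cc(/C=C/c2ccc(OCOC)cc2)cc1OCOC | intermediate
21 | [4-(methoxymethoxy)phenyl]methanol | COCOc1ccc(CO)cc1 | intermediate
22 | (1S,4S,5S)-4,7,7-trimethyl-6-thiabicyclo[3.2.1]octane ((1S,4S,5S)-isothiocineole) | C[C@H]1CC[C@H]2C[C@@H]1SC2(C)C | starting material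
23 | 1-(bromomethyl)-4-(methoxymethoxy)benzene | COCOc1ccc(CBr)cc1 | intermediate
24 | (1S,4S,5S)-6-[4-(methoxymethoxy)benzyl]-4,7,7-trimethyl-6-thiabicyclo[3.2.1]octan-6-ium tetrafluoroborate (one diastereomer at sulfur; sulfur configuration not written) | C[C@H]1CC[C@H]2C[C@@H]1[S+](Cc1ccc(OCOC)cc1)C2(C)C.F[B-](F)(F)F | intermediate
25 | 6-lithio derivative of 16 (lithium in place of bromine) | COc1cc([C@H]2Oc3cc([Li])cc(OCOC)c3[C@@H]2c2cc(OCOC)cc(OCOC)c2)ccc1OCOC | intermediate
26 | sodium phenoxide of 20 | [Na+].[O-]c1cc(/C=C/c2ccc(OCOC)cc2)cc(OCOC)c1C=O | intermediate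
27 | carbinol: the 6-position of the (2S,3S)-dihydrobenzofuran of 16 bears CH(OH) attached to C1 of a 2-hydroxy-6-(methoxymethoxy)-4-[(E)-4-(methoxymethoxy)styryl]phenyl ring (two epimers at the carbinol carbon) | COc1cc([C@H]2Oc3cc(C(O)c4c(O)cc(/C=C/c5ccc(OCOC)cc5)cc4OCOC)cc(OCOC)c3[C@@H]2c2cc(OCOC)cc(OCOC)c2)ccc1OCOC | intermediate
28 | sulfone: as 27 with 4-methylbenzenesulfonyl in place of the carbinol hydroxyl (two epimers at the sulfonyl carbon) | COc1cc([C@H]2Oc3cc(C(c4c(O)cc(/C=C/c5ccc(OCOC)cc5)cc4OCOC)S(=O)(=O)c4ccc(C)cc4)cc(OCOC)c3[C@@H]2c2cc(OCOC)cc(OCOC)c2)ccc1OCOC | intermediate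
29 | sulfonium ylide of 24 (benzylic carbanion on sulfur) | C[C@H]1CC[C@H]2C[C@@H]1[S+]([CH-]c1ccc(OCOC)cc1)C2(C)C | intermediate
30 | o-quinone methide: 6-(arylmethylidene)-5-(methoxymethoxy)-3-[(E)-4-(methoxymethoxy)styryl]cyclohexa-2,4-dien-1-one, the aryl being the 6-position of the (2S,3S)-dihydrobenzofuran of 16 | COc1cc([C@H]2Oc3cc(C=C4C(=O)C=C(/C=C/c5ccc(OCOC)cc5)C=C4OCOC)cc(OCOC)c3[C@@H]2c2cc(OCOC)cc(OCOC)c2)ccc1OCOC | intermediate
31 | heptakis-O-(methoxymethyl) gnetin K: (2R,3R)-trans styryl-bearing dihydrobenzofuran attached through C3 to the 6-position of the (2S,3S)-trans first dihydrobenzofuran, all seven phenols as MOM ethers | COc1cc([C@H]2Oc3cc([C@@H]4c5c(OCOC)cc(/C=C/c6ccc(OCOC)cc6)cc5O[C@H]4c4ccc(OCOC)cc4)cc(OCOC)c3[C@@H]2c2cc(OCOC)cc(OCOC)c2)ccc1OCOC | intermediate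
32 | gnetin K | COc1cc([C@H]2Oc3cc([C@@H]4c5c(O)cc(/C=C/c6ccc(O)cc6)cc5O[C@H]4c4ccc(O)cc4)cc(O)c3[C@@H]2c2cc(O)cc(O)c2)ccc1O | target

**Totals**

Total step count: 15. Longest linear sequence: 7 steps (1, 2, 4, 7, 13, 14, 15).

**Steps most likely to fail**

Step 14. The ylide may discriminate its faces poorly, or add too slowly to the hindered, donor-stabilised quinone methide. Quinone methide oligomerisation, O-benzylation of the phenoxide by the sulfonium salt, or formation of the cis ring could then take over. The fallback uses known chemistry and sets out from carbinol 27, obtained by quenching step 13 with aqueous NH4Cl instead of the sulfinic acid. MnO2 in CH2Cl2 should oxidise it to the 2-hydroxybenzophenone F1. Its hydrogen-bonded phenol is alkylated with benzylic bromide 23 (K2CO3, DMF) to the benzyl ether F2. Hydrazine (EtOH, AcOH cat., 80 °C) gives the hydrazone F3, and MnO2 oxidises this to the diaryldiazomethane F4. Without isolation, a dirhodium tetracarboxylate, Rh2(S-PTAD)4 or its enantiomer (dirhodium tetrakis[(1-adamantyl)(N-phthalimido)acetate], whichever delivers 3R), should effect 1,5 C–H insertion of the donor/donor carbene into the 4-alkoxybenzylic ether CH2, the most hydridic C–H within reach, to give the cis-2,3-diaryl dihydrobenzofuran F5. The acid treatment of step 15 then removes the MOM groups and epimerises C2 through the ring-opened 4-hydroxybenzyl cation to the trans isomer, so the fallback comes back to the route at 32.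

Step 7. The same processes may interfere as in step 14, here without a second chance to correct the enantiomeric purity of the first dihydrobenzofuran. The fallback uses known chemistry and sets out from carbinol 7, obtained by quenching step 4 with aqueous NH4Cl. MnO2 oxidation gives the benzophenone F6, and alkylation of its phenol with benzylic bromide 12 (K2CO3, DMF) gives the benzyl ether F7. Hydrazine converts this to the hydrazone F8, and MnO2 to the diazo compound F9. Carbene C–H insertion with the enantiomer of the dirhodium catalyst that delivers 3S should give the cis dihydrobenzofuran F10. HCl in MeOH removes the four MOM groups and epimerises C2 to the trans tetraphenol F11, and MOMCl with NaH returns the route to 16.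

Step 13. The aryllithium may be quenched by proton transfer, may open the dihydrofuran ring after benzylic deprotonation, or may add sluggishly to the hindered phenoxide aldehyde. The fallback avoids the organolithium and sets out from 16. Miyaura borylation (PdCl2(dppf), bis(pinacolato)diboron, KOAc, dioxane, 90 °C) should give the pinacol boronate F12. Rhodium-catalysed 1,2-addition of F12 to aldehyde 20 ([RhCl(cod)]2, KOH, dioxane/H2O, 60 °C) gives carbinol 27. Treatment with p-TolSO2H in CH2Cl2 then rejoins the route at 28.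

**Further compounds**

F1 | step 14 | ketone from 27: [2-hydroxy-6-(methoxymethoxy)-4-styrylphenyl](dihydrobenzofuran-6-yl)methanone | COc1cc([C@H]2Oc3cc(C(=O)c4c(O)cc(/C=C/c5ccc(OCOC)cc5)cc4OCOC)cc(OCOC)c3[C@@H]2c2cc(OCOC)cc(OCOC)c2)ccc1OCOC
F2 | step 14 | 4-(methoxymethoxy)benzyl ether of F1 | COc1cc([C@H]2Oc3cc(C(=O)c4c(OCc6ccc(OCOC)cc6)cc(/C=C/c5ccc(OCOC)cc5)cc4OCOC)cc(OCOC)c3[C@@H]2c2cc(OCOC)cc(OCOC)c2)ccc1OCOC
F3 | step 14 | hydrazone of F2 | COc1cc([C@H]2Oc3cc(C(=NN)c4c(OCc6ccc(OCOC)cc6)cc(/C=C/c5ccc(OCOC)cc5)cc4OCOC)cc(OCOC)c3[C@@H]2c2cc(OCOC)cc(OCOC)c2)ccc1OCOC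
F4 | step 14 | diaryldiazomethane from F3 | COc1cc([C@H]2Oc3cc(C(=[N+]=[N-])c4c(OCc6ccc(OCOC)cc6)cc(/C=C/c5ccc(OCOC)cc5)cc4OCOC)cc(OCOC)c3[C@@H]2c2cc(OCOC)cc(OCOC)c2)ccc1OCOC
F5 | step 14 | C2 epimer of 31, (2S,3R)-cis in the styryl-bearing dihydrobenzofuran | COc1cc([C@H]2Oc3cc([C@@H]4c5c(OCOC)cc(/C=C/c6ccc(OCOC)cc6)cc5O[C@@H]4c4ccc(OCOC)cc4)cc(OCOC)c3[C@@H]2c2cc(OCOC)cc(OCOC)c2)ccc1OCOC
F6 | step 7 | [4-bromo-2-hydroxy-6-(methoxymethoxy)phenyl][3,5-bis(methoxymethoxy)phenyl]methanone | O=C(c1cc(OCOC)cc(OCOC)c1)c1c(O)cc(Br)cc1OCOC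
F7 | step 7 | 3-methoxy-4-(methoxymethoxy)benzyl ether of F6 | O=C(c1cc(OCOC)cc(OCOC)c1)c1c(OCc2ccc(OCOC)c(OC)c2)cc(Br)cc1OCOC
F8 | step 7 | hydrazone of F7 | NN=C(c1cc(OCOC)cc(OCOC)c1)c1c(OCc2ccc(OCOC)c(OC)c2)cc(Br)cc1OCOC
F9 | step 7 | diaryldiazomethane from F8 | [N-]=[N+]=C(c1cc(OCOC)cc(OCOC)c1)c1c(OCc2ccc(OCOC)c(OC)c2)cc(Br)cc1OCOC
F10 | step 7 | C2 epimer of 16, (2R,3S)-cis | COc1cc([C@@H]2Oc3cc(Br)cc(OCOC)c3[C@@H]2c2cc(OCOC)cc(OCOC)c2)ccc1OCOC
F11 | step 7 | (2S,3S)-6-bromo-3-(3,5-dihydroxyphenyl)-2-(4-hydroxy-3-methoxyphenyl)-2,3-dihydro-1-benzofuran-4-ol | COc1cc([C@H]2Oc3cc(Br)cc(O)c3[C@@H]2c2cc(O)cc(O)c2)ccc1O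
F12 | step 13 | pinacol boronate of 16 (4,4,5,5-tetramethyl-1,3,2-dioxaborolan-2-yl in place of bromine) | COc1cc([C@H]2Oc3cc(B4OC(C)(C)C(C)(C)O4)cc(OCOC)c3[C@@H]2c2cc(OCOC)cc(OCOC)c2)ccc1OCOC
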